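The route rests on closing the seven-membered ring at the C7–C8 bond (longipinane numbering) by an intramolecular Claisen condensation: the methyl group (C8) of an acetyl unit on cyclobutane carbon C10 attacks an ester carbon (C7) that is carried, via the gem-dimethyl carbon C6, on C5. The step exploits two features: C8 sits between two oxygenated carbons that are each backed by a quaternary carbon, so only one enolate and one acceptor can form; and the C7/C9 anti-diol is locally C2-symmetric (both R), so one catalyst-controlled reduction of the resulting 1,3-diketone sets both centres. The precursor, a 6,7-disubstituted bicyclo[3.1.1]heptane, comes from an intramolecular ketene–diene [2+2] cycloaddition.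

Key step: step 11

Remark: the configuration in the target SMILES is taken as the natural one. Tricyclic compounds carry longipinane numbers (C1 carbonyl carbon, C2=C3, C4 and C11 the cyclobutane CH groups next to C3 and C1, C5 the cyclobutane CH bearing C6, C7–C9 the oxygenated unit, C10 the quaternary cyclobutane carbon). On the one-carbon bridges (C6, C7) of the bicyclo[3.1.1]heptanes, syn means toward the C2–C4 bridge and anti away from it.

Step 1
Reactants: 1 (E)-3-methylpent-2-en-4-yn-1-ol
Product: 2 (E)-3-methylpenta-2,4-dien-1-ol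
Conditions: H2 (1 atm), 5% Pd/CaCO3 poisoned with Pb(OAc)2, quinoline, EtOAc, rt
Reagents that add atoms: none
Why: Semi-hydrogenation of the terminal alkyne on poisoned palladium should stop at the vinyl group and leave the E trisubstituted alkene and its geometry untouched.

Step 2
Reactants: 2 (E)-3-methylpenta-2,4-dien-1-ol
Product: 3 (E)-3-methylpenta-2,4-dienal
Conditions: MnO2 (10 equiv), CH2Cl2, rt; used as a solution
Reagents that add atoms: none
Why: Allylic alcohol oxidation with MnO2 should give the conjugated dienal without E/Z scrambling; no stereocentre is involved.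

Step 3
Reactants: 4 ethyl 3-methylbut-2-enoate
Product: 6 (1Z)-1-ethoxy-3-methyl-1-(tert-butyldimethylsilyloxy)buta-1,3-diene, via lithium dienolate 5 (not isolated)
Conditions: LiN(i-Pr)2, THF, −78 °C; t-BuMe2SiCl, DMPU, −78 °C → rt
Reagents that add atoms: tert-butyldimethylsilyl chloride, C[Si](C)(Cl)C(C)(C)C
Why: γ-Deprotonation of the enoate and O-silylation of the extended enolate give the silyl dienol ether needed for a vinylogous Mukaiyama aldol reaction.

Step 4
Reactants: 3 (E)-3-methylpenta-2,4-dienal; 6 (1Z)-1-ethoxy-3-methyl-1-(tert-butyldimethylsilyloxy)buta-1,3-diene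
Product: 8 ethyl (2E,5S,6E)-5-hydroxy-3,7-dimethylnona-2,6,8-trienoate, via trichlorosilyl ether 7 (not isolated)
Conditions: SiCl4 (1.1 equiv), (S,S)-bisphosphoramide catalyst [two N,N'-dimethyl-1,1'-binaphthyl-2,2'-diamine P(=O) units joined N(Me)–(CH2)5–N(Me)] (5 mol%), i-Pr2NEt (10 mol%), CH2Cl2, −78 °C; aq. NaHCO3
Reagents that add atoms: none
Why: Catalytic enantioselective vinylogous Mukaiyama aldol addition: the Lewis-base-bound trichlorosilyl cation activates the aldehyde for 1,2-attack by the γ-carbon of the dienolate, the catalyst antipode being the one chosen to direct attack to the Si face, which sets C5 as S and gives the 2E enoate from the s-trans dienolate.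

Step 5
Reactants: 8 ethyl (2E,5S,6E)-5-hydroxy-3,7-dimethylnona-2,6,8-trienoate
Product: 9 ethyl (2E,5S,6E)-5-(tert-butyldimethylsilyloxy)-3,7-dimethylnona-2,6,8-trienoate
Conditions: t-BuMe2SiCl, imidazole, DMF, rt
Reagents that add atoms: tert-butyldimethylsilyl chloride, C[Si](C)(Cl)C(C)(C)C
Why: Standard silylation protects the allylic alcohol for the ketene and enolate chemistry that follows.

Step 6
Reactants: 9 ethyl (2E,5S,6E)-5-(tert-butyldimethylsilyloxy)-3,7-dimethylnona-2,6,8-trienoate
Product: 11 (2E,5S,6E)-5-(tert-butyldimethylsilyloxy)-3,7-dimethylnona-2,6,8-trienoic acid, via lithium carboxylate 10 (not isolated)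
Conditions: LiOH, THF/MeOH/H2O (3:1:1), rt; 1 M HCl to pH 4, 0 °C
Reagents that add atoms: lithium hydroxide, [Li+].[OH-]
Why: Saponification of the ethyl ester; the silyl ether should survive the brief mild acidification.

Step 7
Reactants: 11 (2E,5S,6E)-5-(tert-butyldimethylsilyloxy)-3,7-dimethylnona-2,6,8-trienoic acid
Product: 14 (1R,4S,5R,7R)-4-(tert-butyldimethylsilyloxy)-7-ethenyl-7-methyl-2-methylidenebicyclo[3.1.1]heptan-6-one, via acid chloride 12 (not isolated), via vinylketene 13 (not isolated)
Conditions: 1-chloro-N,N,2-trimethylprop-1-en-1-amine (1.2 equiv), CH2Cl2, 0 °C → rt; then slow addition to Et3N (3 equiv), toluene, 110 °C, 0.01 M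
Reagents that add atoms: none
Why: Neutral acid chloride formation and 1,4-dehydrochlorination through the C3 methyl group (cis to the carbonyl in the 2E acid) give a vinylketene that should undergo the crossed intramolecular [2+2] ketene–alkene cycloaddition known for bergamotene-type ketones: the carbonyl carbon bonds to the diene terminus C6 and the α-carbon to the allyl-cation-stabilised C7, the alkene geometry is transferred so that the methyl ends syn and the vinyl anti, and the silyloxy carbon directs the ketene to the alkene face that keeps OTBS away from the C7 methyl (allylic 1,3-strain), which fixes C1, C5 and C7.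

Step 8
Reactants: 14 (1R,4S,5R,7R)-4-(tert-butyldimethylsilyloxy)-7-ethenyl-7-methyl-2-methylidenebicyclo[3.1.1]heptan-6-one; 15 methyl 2-methylpropanoate
Product: 18 methyl 2-[(1R,4S,5R,6R,7R)-4-(tert-butyldimethylsilyloxy)-7-ethenyl-6-(2-methoxy-2-oxoacetoxy)-7-methyl-2-methylidenebicyclo[3.1.1]heptan-6-yl]-2-methylpropanoate, via lithium ester enolate 16 (not isolated), via lithium alkoxide 17 (not isolated)
Conditions: LiN(i-Pr)2 (1.6 equiv), 15 (1.6 equiv), THF, −78 °C; 14, −78 °C; ClC(O)CO2Me (2.5 equiv), −78 → 0 °C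
Reagents that add atoms: methyl chlorooxoacetate, COC(=O)C(=O)Cl
Why: Aldol-type addition of the lithium ester enolate to the strained cyclobutanone, which cannot enolise (bridgehead α-carbons); the nucleophile should enter anti to the three-carbon bridge because a syn tert-alkyl group would be wedged against C3, and the tertiary alkoxide is acylated cold to stop retro-aldol cleavage.

Step 9
Reactants: 18 the methyl oxalate of step 8
Product: 19 methyl 2-[(1R,4S,5R,6S,7R)-4-(tert-butyldimethylsilyloxy)-7-ethenyl-7-methyl-2-methylidenebicyclo[3.1.1]heptan-6-yl]-2-methylpropanoate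
Conditions: Bu3SnH (2 equiv), AIBN (0.2 equiv), toluene, 110 °C
Reagents that add atoms: none
Why: Radical deoxygenation of the tertiary methyl oxalate (Barton–McCombie type; no β-hydrogen is available for elimination): the cyclobutyl radical should keep the bulky ester-bearing carbon anti and take hydrogen on the bridge side, so C6 ends with the side chain anti whatever the facial course of step 8.

Step 10
Reactants: 19 the vinyl ester of step 9
Product: 20 methyl 2-[(1R,4S,5R,6S,7R)-7-acetyl-4-(tert-butyldimethylsilyloxy)-7-methyl-2-methylidenebicyclo[3.1.1]heptan-6-yl]-2-methylpropanoate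
Conditions: PdCl2 (10 mol%), CuCl (1 equiv), O2 (1 atm), DMF/H2O (7:1), rt
Reagents that add atoms: water, O
Why: Wacker oxidation should convert the monosubstituted vinyl group into the methyl ketone with Markovnikov selectivity; the 1,1-disubstituted exocyclic alkene reacts far more slowly.

Step 11
Reactants: 20 the keto ester of step 10
Product: 23 (1S,4R,5S,10R,11R)-1-(tert-butyldimethylsilyloxy)longipin-3(12)-ene-7,9-dione, via lithium ketone enolate 21 (not isolated), via lithium diketonate 22 (not isolated)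
Conditions: LiN(SiMe3)2 (2.5 equiv), THF, −78 → 40 °C; aq. NH4Cl
Reagents that add atoms: none
Why: LiN(SiMe3)2 removes a proton from the only enolisable carbon of the ketone, the acetyl methyl C8 (C10 is quaternary); the enolate carbon adds to the ester carbonyl C7, methoxide leaves, and the product is drained off as its stabilised diketonate 22, which makes the condensation irreversible. The closest known reaction is the intramolecular Claisen (Dieckmann-type) condensation of keto esters to cyclic 1,3-diketones, and the same hindered bond type is made when pinacolone is acylated with methyl pivalate. The seven-membered carbocycle closes in the 7-(enolendo)-exo-trig mode and is favoured because the acetyl group on C10 and the ester chain on C5 are both anti on the cyclobutane and lie about 3 Å apart. No stereocentre is created: C7 and C9 are left as carbonyl groups on purpose, since the scaffold offers no bias between the two faces of either carbon. The step needs only regioselectivity (one donor, one acceptor), which the quaternary carbons C6 and C10 secure, and any O-acylation to an enol lactone is reversed by methoxide.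

Step 12
Reactants: 23 the tricyclic 1,3-diketone of step 11
Product: 25 (1S,4R,5S,7R,9R,10R,11R)-1-(tert-butyldimethylsilyloxy)longipin-3(12)-ene-7,9-diol, via bis(catecholboronate) 24 (not isolated)
Conditions: (S)-1-methyl-3,3-diphenyltetrahydro-1H,3H-pyrrolo[1,2-c][1,3,2]oxazaborole (0.5 equiv), catecholborane (5 equiv), toluene, −78 → −30 °C; MeOH, aq. NaHCO3
Reagents that add atoms: none
Why: Corey–Bakshi–Shibata reduction: each carbonyl has a quaternary α-carbon as the large group and the C8 methylene as the small one, so the S catalyst should deliver hydride to give R at both C7 and C9 (the anti diol) under reagent control, and catecholborane at low temperature spares the exocyclic alkene.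

Step 13
Reactants: 25 the 7,9-diol of step 12; 26 (E)-2-methylbut-2-enoyl chloride
Product: 27 (1S,4R,5S,7R,9R,10R,11R)-1-(tert-butyldimethylsilyloxy)-7-hydroxylongipin-3(12)-en-9-yl (E)-2-methylbut-2-enoate
Conditions: 26 (1.1 equiv), pyridine, 4-(dimethylamino)pyridine (0.1 equiv), CH2Cl2, −20 °C
Reagents that add atoms: none
Why: The C9 hydroxyl, next to the tied-back cyclobutane carbon C10, is less hindered than the neopentyl C7 hydroxyl next to the gem-dimethyl carbon, so one equivalent of acid chloride should acylate O9 selectively; acyl migration is impossible between the trans hydroxyls of the ring.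

Step 14
Reactants: 27 the 9-monoester of step 13; 28 3-methylbutanoyl chloride
Product: 29 (1S,4R,5S,7R,9R,10R,11R)-1-(tert-butyldimethylsilyloxy)-7-(3-methylbutanoyloxy)longipin-3(12)-en-9-yl (E)-2-methylbut-2-enoate
Conditions: 28 (3 equiv), 4-(dimethylamino)pyridine (1 equiv), pyridine, 40 °C
Reagents that add atoms: none
Why: Forcing nucleophilic-catalysed acylation with an unhindered acid chloride should esterify the remaining neopentyl hydroxyl without touching C7.

Step 15
Reactants: 29 the silylated diester of step 14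
Product: 30 (1S,4R,5S,7R,9R,10R,11R)-1-hydroxy-7-(3-methylbutanoyloxy)longipin-3(12)-en-9-yl (E)-2-methylbut-2-enoate
Conditions: Bu4NF (3 equiv), AcOH (3 equiv), THF, rt → 40 °C
Reagents that add atoms: none
Why: Fluoride cleaves the silyl ether, and acetic acid buffering protects both esters and the acid-sensitive alkene.

Step 16
Reactants: 30 the 1-hydroxy diester of step 15
Product: 32 (4R,5S,7R,9R,10R,11R)-7-(3-methylbutanoyloxy)-9-[(E)-2-methylbut-2-enoyloxy]longipin-2-en-1-one, via exocyclic enone 31 (not isolated)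
Conditions: 1,1,1-triacetoxy-1,1-dihydro-1,2-benziodoxol-3(1H)-one (DMP, 1.5 equiv), pyridine (5 equiv), CH2Cl2, 0 °C → rt; then DBU (0.3 equiv), rt
Reagents that add atoms: none
Why: Periodinane oxidation gives the β,γ-unsaturated ketone, and base moves the exocyclic double bond into conjugation (thermodynamic, verbenone-type enone); C11 is a bridgehead and cannot epimerise.

Compound list
1 | (E)-3-methylpent-2-en-4-yn-1-ol | C#C/C(C)=C/CO | starting material
2 | (E)-3-methylpenta-2,4-dien-1-ol | C=C/C(C)=C/CO | intermediate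
3 | (E)-3-methylpenta-2,4-dienal | C=C/C(C)=C/C=O | intermediate
4 | ethyl 3-methylbut-2-enoate | CCOC(=O)C=C(C)C | starting material
5 | lithium (1E)-1-ethoxy-3-methylbuta-1,3-dien-1-olate (not isolated) | C=C(C)/C=C(/OCC)[O-].[Li+] | intermediate
6 | (1Z)-1-ethoxy-3-methyl-1-(tert-butyldimethylsilyloxy)buta-1,3-diene | C=C(C)/C=C(/OCC)O[Si](C)(C)C(C)(C)C | intermediate
7 | ethyl (2E,5S,6E)-3,7-dimethyl-5-(trichlorosilyloxy)nona-2,6,8-trienoate (not isolated) | CCOC(=O)/C=C(\C)C[C@H](O[Si](Cl)(Cl)Cl)/C=C(\C)C=C | intermediate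
8 | ethyl (2E,5S,6E)-5-hydroxy-3,7-dimethylnona-2,6,8-trienoate | CCOC(=O)/C=C(\C)C[C@H](O)/C=C(\C)C=C | intermediate
9 | ethyl (2E,5S,6E)-5-(tert-butyldimethylsilyloxy)-3,7-dimethylnona-2,6,8-trienoate | CCOC(=O)/C=C(\C)C[C@H](O[Si](C)(C)C(C)(C)C)/C=C(\C)C=C | intermediate
10 | lithium (2E,5S,6E)-5-(tert-butyldimethylsilyloxy)-3,7-dimethylnona-2,6,8-trienoate (not isolated) | [Li+].[O-]C(=O)/C=C(\C)C[C@H](O[Si](C)(C)C(C)(C)C)/C=C(\C)C=C | intermediate
11 | (2E,5S,6E)-5-(tert-butyldimethylsilyloxy)-3,7-dimethylnona-2,6,8-trienoic acid | OC(=O)/C=C(\C)C[C@H](O[Si](C)(C)C(C)(C)C)/C=C(\C)C=C | intermediate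
12 | (2E,5S,6E)-5-(tert-butyldimethylsilyloxy)-3,7-dimethylnona-2,6,8-trienoyl chloride (not isolated) | ClC(=O)/C=C(\C)C[C@H](O[Si](C)(C)C(C)(C)C)/C=C(\C)C=C | intermediate
13 | (5S,6E)-5-(tert-butyldimethylsilyloxy)-7-methyl-3-methylidenenona-1,6,8-trien-1-one, vinylketene (not isolated) | O=C=CC(=C)C[C@H](O[Si](C)(C)C(C)(C)C)/C=C(\C)C=C | intermediate
14 | (1R,4S,5R,7R)-4-(tert-butyldimethylsilyloxy)-7-ethenyl-7-methyl-2-methylidenebicyclo[3.1.1]heptan-6-one (methyl syn, vinyl anti, OTBS trans to the C7 bridge) | C=C[C@@]1(C)[C@@H]2[C@@H](O[Si](C)(C)C(C)(C)C)CC(=C)[C@H]1C2=O | intermediate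
15 | methyl 2-methylpropanoate | COC(=O)C(C)C | starting material
16 | lithium 1-methoxy-2-methylprop-1-en-1-olate (not isolated) | [Li+].[O-]C(OC)=C(C)C | intermediate
17 | lithium alkoxide of the aldol adduct of 14 and 16, ester chain anti and O syn on C6 (not isolated) | C=C[C@@]1(C)[C@@H]2[C@@H](O[Si](C)(C)C(C)(C)C)CC(=C)[C@H]1[C@]2([O-])C(C)(C)C(=O)OC.[Li+] | intermediate
18 | methyl 2-[(1R,4S,5R,6R,7R)-4-(tert-butyldimethylsilyloxy)-7-ethenyl-6-(2-methoxy-2-oxoacetoxy)-7-methyl-2-methylidenebicyclo[3.1.1]heptan-6-yl]-2-methylpropanoate | C=C[C@@]1(C)[C@@H]2[C@@H](O[Si](C)(C)C(C)(C)C)CC(=C)[C@H]1[C@]2(OC(=O)C(=O)OC)C(C)(C)C(=O)OC | intermediate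
19 | methyl 2-[(1R,4S,5R,6S,7R)-4-(tert-butyldimethylsilyloxy)-7-ethenyl-7-methyl-2-methylidenebicyclo[3.1.1]heptan-6-yl]-2-methylpropanoate (side chain anti) | C=C[C@@]1(C)[C@@H]2[C@@H](O[Si](C)(C)C(C)(C)C)CC(=C)[C@H]1[C@@H]2C(C)(C)C(=O)OC | intermediate
20 | methyl 2-[(1R,4S,5R,6S,7R)-7-acetyl-4-(tert-butyldimethylsilyloxy)-7-methyl-2-methylidenebicyclo[3.1.1]heptan-6-yl]-2-methylpropanoate | CC(=O)[C@@]1(C)[C@@H]2[C@@H](O[Si](C)(C)C(C)(C)C)CC(=C)[C@H]1[C@@H]2C(C)(C)C(=O)OC | intermediate
21 | lithium enolate of 20 at the acetyl methyl group (not isolated) | [Li+].C=C([O-])[C@@]1(C)[C@@H]2[C@@H](O[Si](C)(C)C(C)(C)C)CC(=C)[C@H]1[C@@H]2C(C)(C)C(=O)OC | intermediate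
22 | lithium enolate of diketone 23 (not isolated) | [Li+].[O-]C1=CC(=O)C(C)(C)[C@@H]2[C@H]3[C@@H](O[Si](C)(C)C(C)(C)C)CC(=C)[C@@H]2[C@]31C | intermediate
23 | (1S,4R,5S,10R,11R)-1-(tert-butyldimethylsilyloxy)longipin-3(12)-ene-7,9-dione | O=C1CC(=O)C(C)(C)[C@@H]2[C@H]3[C@@H](O[Si](C)(C)C(C)(C)C)CC(=C)[C@@H]2[C@]31C | intermediate
24 | 7,9-bis(1,3,2-benzodioxaborol-2-yl) ether of diol 25 (not isolated) | B1(Oc2ccccc2O1)O[C@@H]3C[C@@H](OB4Oc5ccccc5O4)C(C)(C)[C@@H]6[C@H]7[C@@H](O[Si](C)(C)C(C)(C)C)CC(=C)[C@@H]6[C@]73C | intermediate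
25 | (1S,4R,5S,7R,9R,10R,11R)-1-(tert-butyldimethylsilyloxy)longipin-3(12)-ene-7,9-diol | O[C@@H]1C[C@@H](O)C(C)(C)[C@@H]2[C@H]3[C@@H](O[Si](C)(C)C(C)(C)C)CC(=C)[C@@H]2[C@]31C | intermediate
26 | (E)-2-methylbut-2-enoyl chloride (tigloyl chloride) | C/C=C(\C)C(=O)Cl | starting material
27 | (1S,4R,5S,7R,9R,10R,11R)-1-(tert-butyldimethylsilyloxy)-7-hydroxylongipin-3(12)-en-9-yl (E)-2-methylbut-2-enoate | C/C=C(\C)C(=O)O[C@@H]1C[C@@H](O)C(C)(C)[C@@H]2[C@H]3[C@@H](O[Si](C)(C)C(C)(C)C)CC(=C)[C@@H]2[C@]31C | intermediate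
28 | 3-methylbutanoyl chloride (isovaleryl chloride) | CC(C)CC(=O)Cl | starting material
29 | (1S,4R,5S,7R,9R,10R,11R)-1-(tert-butyldimethylsilyloxy)-7-(3-methylbutanoyloxy)longipin-3(12)-en-9-yl (E)-2-methylbut-2-enoate | C/C=C(\C)C(=O)O[C@@H]1C[C@@H](OC(=O)CC(C)C)C(C)(C)[C@@H]2[C@H]3[C@@H](O[Si](C)(C)C(C)(C)C)CC(=C)[C@@H]2[C@]31C | intermediate
30 | (1S,4R,5S,7R,9R,10R,11R)-1-hydroxy-7-(3-methylbutanoyloxy)longipin-3(12)-en-9-yl (E)-2-methylbut-2-enoate | C/C=C(\C)C(=O)O[C@@H]1C[C@@H](OC(=O)CC(C)C)C(C)(C)[C@@H]2[C@H]3[C@@H](O)CC(=C)[C@@H]2[C@]31C | intermediate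
31 | (4R,5S,7R,9R,10R,11R)-7-(3-methylbutanoyloxy)-9-[(E)-2-methylbut-2-enoyloxy]longipin-3(12)-en-1-one (not isolated) | C/C=C(\C)C(=O)O[C@@H]1C[C@@H](OC(=O)CC(C)C)C(C)(C)[C@@H]2[C@H]3C(=O)CC(=C)[C@@H]2[C@]31C | intermediate
32 | (4R,5S,7R,9R,10R,11R)-7-(3-methylbutanoyloxy)-9-[(E)-2-methylbut-2-enoyloxy]longipin-2-en-1-one (CNP0194415.1) | C/C=C(\C)C(=O)O[C@@H]1C[C@@H](OC(=O)CC(C)C)C(C)(C)[C@@H]2[C@H]3C(=O)C=C(C)[C@@H]2[C@]31C | target

Total step count: 16. Longest linear sequence: 15 steps (from 1 through steps 1, 2 and 4–16; step 3 prepares the second fragment).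

Steps most likely to fail

Step 8. The tetrasubstituted ester enolate may fail to add to the doubly flanked cyclobutanone, or the addition may revert before the alkoxide is trapped. The fallback uses a smaller, more nucleophilic carbanion and closes the ring through a nitrile. From 14, lithiated 2-methylpropanenitrile (LiN(i-Pr)2, THF, −78 °C) should add to give lithium alkoxide F1, acylated in the flask by methyl chlorooxoacetate to the oxalate nitrile F2. Bu3SnH/AIBN should give nitrile F3, and the Wacker oxidation keto nitrile F4. KOt-Bu in THF should then add the methyl ketone enolate to the nitrile (Thorpe-type closure of the same C7–C8 bond) to give enaminone F5. Hydrolysis of F5 in aqueous acetic acid returns to the route at diketone 23.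

Step 13. The rate difference between the two hindered hydroxyls may be too small, giving statistical acylation. The fallback differentiates the oxygens by an Evans–Tishchenko reduction instead of by sterics, and also avoids any enolisation or hydroboration problem in step 12. From 19, i-Bu2AlH (CH2Cl2, −78 °C) should give aldehyde F6, and the Wacker oxidation keto aldehyde F7. LiN(SiMe3)2 (THF, −78 °C) should close the C7–C8 bond by aldol addition to give the 7R hydroxy ketone F8 together with its 7S epimer F9. No facial bias is expected here, so F9 would be returned to the mixture by retro-aldol equilibration with K2CO3 in methanol. SmI2 (30 mol%) and 3-methylbutanal (THF, −10 °C) should convert F8 into the hydroxy ester F10 by intramolecular hydride transfer, which places the 3-methylbutanoate on O7 and the new 9R hydroxyl anti. Acylation of F10 with 26 under the conditions of step 13 returns to the route at 29.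

Step 7. The base may deprotonate the acid chloride at C4 instead of the C3 methyl group, giving a dienylketene that cannot cyclise, and the ketene may oligomerise at the temperature needed. The fallback moves the double bond first. From 9, LiN(i-Pr)2 in THF/DMPU at −78 °C followed by a cold acetic acid quench (kinetic α-protonation of the dienolate) should give the deconjugated ester F11. LiOH should give the deconjugated acid F12, and the chloro-enamine of step 7 the acid chloride F13. Simple α-dehydrochlorination of F13 with Et3N, possible at 60–80 °C, should give the same vinylketene 13 and so return to the route at 14.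

Further compounds
F1 | step 8 | lithium alkoxide of the adduct of 14 and lithiated 2-methylpropanenitrile | C=C[C@@]1(C)[C@@H]2[C@@H](O[Si](C)(C)C(C)(C)C)CC(=C)[C@H]1[C@]2([O-])C(C)(C)C#N.[Li+]
F2 | step 8 | methyl oxalate of the tertiary alcohol bearing the 2-cyanopropan-2-yl group on C6 | C=C[C@@]1(C)[C@@H]2[C@@H](O[Si](C)(C)C(C)(C)C)CC(=C)[C@H]1[C@]2(OC(=O)C(=O)OC)C(C)(C)C#N
F3 | step 8 | 2-[4-(tert-butyldimethylsilyloxy)-7-ethenyl-7-methyl-2-methylidenebicyclo[3.1.1]heptan-6-yl]-2-methylpropanenitrile (side chain anti) | C=C[C@@]1(C)[C@@H]2[C@@H](O[Si](C)(C)C(C)(C)C)CC(=C)[C@H]1[C@@H]2C(C)(C)C#N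
F4 | step 8 | 2-[7-acetyl-4-(tert-butyldimethylsilyloxy)-7-methyl-2-methylidenebicyclo[3.1.1]heptan-6-yl]-2-methylpropanenitrile | CC(=O)[C@@]1(C)[C@@H]2[C@@H](O[Si](C)(C)C(C)(C)C)CC(=C)[C@H]1[C@@H]2C(C)(C)C#N
F5 | step 8 | 7-amino-1-(tert-butyldimethylsilyloxy)longipina-3(12),7-dien-9-one (enaminone) | O=C1C=C(N)C(C)(C)[C@@H]2[C@H]3[C@@H](O[Si](C)(C)C(C)(C)C)CC(=C)[C@@H]2[C@]31C
F6 | step 13 | 2-[4-(tert-butyldimethylsilyloxy)-7-ethenyl-7-methyl-2-methylidenebicyclo[3.1.1]heptan-6-yl]-2-methylpropanal | C=C[C@@]1(C)[C@@H]2[C@@H](O[Si](C)(C)C(C)(C)C)CC(=C)[C@H]1[C@@H]2C(C)(C)C=O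
F7 | step 13 | 2-[7-acetyl-4-(tert-butyldimethylsilyloxy)-7-methyl-2-methylidenebicyclo[3.1.1]heptan-6-yl]-2-methylpropanal | CC(=O)[C@@]1(C)[C@@H]2[C@@H](O[Si](C)(C)C(C)(C)C)CC(=C)[C@H]1[C@@H]2C(C)(C)C=O
F8 | step 13 | (7R)-1-(tert-butyldimethylsilyloxy)-7-hydroxylongipin-3(12)-en-9-one | O=C1C[C@@H](O)C(C)(C)[C@@H]2[C@H]3[C@@H](O[Si](C)(C)C(C)(C)C)CC(=C)[C@@H]2[C@]31C
F9 | step 13 | (7S)-1-(tert-butyldimethylsilyloxy)-7-hydroxylongipin-3(12)-en-9-one | O=C1C[C@H](O)C(C)(C)[C@@H]2[C@H]3[C@@H](O[Si](C)(C)C(C)(C)C)CC(=C)[C@@H]2[C@]31C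
F10 | step 13 | (7R,9R)-1-(tert-butyldimethylsilyloxy)-9-hydroxylongipin-3(12)-en-7-yl 3-methylbutanoate | O[C@@H]1C[C@@H](OC(=O)CC(C)C)C(C)(C)[C@@H]2[C@H]3[C@@H](O[Si](C)(C)C(C)(C)C)CC(=C)[C@@H]2[C@]31C
F11 | step 7 | ethyl (5S,6E)-5-(tert-butyldimethylsilyloxy)-7-methyl-3-methylidenenona-6,8-dienoate | CCOC(=O)CC(=C)C[C@H](O[Si](C)(C)C(C)(C)C)/C=C(\C)C=C
F12 | step 7 | (5S,6E)-5-(tert-butyldimethylsilyloxy)-7-methyl-3-methylidenenona-6,8-dienoic acid | OC(=O)CC(=C)C[C@H](O[Si](C)(C)C(C)(C)C)/C=C(\C)C=C
F13 | step 7 | (5S,6E)-5-(tert-butyldimethylsilyloxy)-7-methyl-3-methylidenenona-6,8-dienoyl chloride | ClC(=O)CC(=C)C[C@H](O[Si](C)(C)C(C)(C)C)/C=C(\C)C=C
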